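**Retrosynthetic overview**
- The target (erythro, 7R,8S) comes from its 4-O-benzyl ether by a final hydrogenolysis. No ring is formed at any stage, because both arenes are bought intact.
- C9–OH and the C8 stereocentre come from anti-selective hydroboration–oxidation of the C8=C9 enol ether in a 2-aryloxy allylic alcohol.
- The key C7–C8 bond joins O-benzylsyringaldehyde (C7, acceptor) to a 1-aryloxyvinyl anion (C8, a masked acyl anion that is a donor at an oxygen-bearing carbon). The aryloxy "mask" is the 8-O-4' ether itself and is never removed. C7 is set by a chiral amino-alkoxide zinc catalyst.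
- The aryl vinyl ether comes from phenol-selective O-vinylation of dihydrosinapyl alcohol, which comes from hydroboration of 4-allyl-2,6-dimethoxyphenol.

Assumption: 4-allyl-2,6-dimethoxyphenol and 4-(benzyloxy)-3,5-dimethoxybenzaldehyde are taken as catalogue chemicals. C7 is the benzylic carbinol carbon, C8 the ether carbon and C9 the CH2OH carbon.

**Step 1**
Reactants: 1 allylsyringol [4-allyl-2,6-dimethoxyphenol]
Product: 3 dihydrosinapyl alcohol [4-(3-hydroxypropyl)-2,6-dimethoxyphenol], via bis(9-BBN) adduct 2 (not isolated)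
Conditions: 9-BBN (2.2 equiv), THF, 0 °C to rt; then NaOH (2.2 equiv), 30% H2O2, 0 °C to rt
Reagents that add atoms: hydrogen peroxide, OO
Why: This is a Brown hydroboration–oxidation in which 9-BBN first borylates the phenolic O–H, then places boron on the terminal allyl carbon, and alkaline peroxide converts C–B into C–OH while hydrolysing the aryl borinate, with no stereocentre formed.

**Step 2**
Reactants: 3 dihydrosinapyl alcohol
Product: 4 aryl vinyl ether [3-[4-(ethenyloxy)-3,5-dimethoxyphenyl]propan-1-ol]
Conditions: 2,4,6-trivinylcyclotriboroxane·pyridine (0.7 equiv), Cu(OAc)2 (2.2 equiv), pyridine (10 equiv), CH2Cl2, rt, N2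
Reagents that add atoms: 2,4,6-trivinylcyclotriboroxane–pyridine complex, C=CB1OB(C=C)OB(C=C)O1.c1ccncc1
Why: This is a Chan–Lam–Evans C–O coupling in which vinyl passes from boron to phenoxide-bound divalent copper, disproportionation with a second divalent copper gives a trivalent copper species that reductively eliminates the aryl vinyl ether, the much less acidic aliphatic OH does not compete, and excluding O2 spares the oxidation-prone phenol.

**Step 3 (key step)**
Reactants: 4 aryl vinyl ether; 5 O-benzylsyringaldehyde [4-(benzyloxy)-3,5-dimethoxybenzaldehyde]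
Product: 9 (1R)-1-[4-(benzyloxy)-3,5-dimethoxyphenyl]-2-[4-(3-hydroxypropyl)-2,6-dimethoxyphenoxy]prop-2-en-1-ol, via dilithio species 6 (not isolated), via bis(ethylzinc) species 7 (not isolated), via zinc alkoxide adduct 8 (not isolated)
Conditions: 4 (1.5 equiv), t-BuLi (3.1 equiv), THF, −78 °C, 45 min; EtZnCl (3.1 equiv, from Et2Zn + ZnCl2), −78 to 0 °C; THF exchanged for toluene, LiCl filtered off; (−)-MIB [(2S)-3-exo-morpholinoisoborneol] (10 mol %), 5 (1.0 equiv), 0 °C, 16 h; H2O; Et3N-washed SiO2
Reagents that add atoms: none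
Why: Proposed new method: after the alcohol is deprotonated, t-BuLi removes the vinylic C–H next to oxygen (enol-ether α-lithiation, the classical masked acyl anion, helped here by lithium chelation to a flanking OMe and by the inductive pull of the aryloxy group), immediate Li-to-Zn exchange at −78 °C stops carbenoid-type loss of aryloxide, and the (1-aryloxyvinyl)(ethyl)zinc transfers its sp2 carbon faster than ethyl to the Si face of 5 within the Noyori-type amino-alkoxide dizinc transition state of (−)-MIB, which sets C7 as R because C8 outranks the aryl group; the closest known reaction types are the amino-alcohol-catalysed asymmetric addition of alkenylzincs derived from alkenyllithiums to aromatic aldehydes and the use of 1-ethoxyvinyl-lithium and -zinc as acetyl anion equivalents, and the new feature is that the aryloxy mask is kept as the 8-O-4' ether.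

**Step 4**
Reactants: 9 (R)-allylic alcohol
Product: 11 (1R,2S)-1-[4-(benzyloxy)-3,5-dimethoxyphenyl]-2-[4-(3-hydroxypropyl)-2,6-dimethoxyphenoxy]propane-1,3-diol, via tris(9-BBN) adduct 10 (not isolated)
Conditions: 9-BBN (4 equiv), THF, 0 °C to rt, 12 h; then NaOH, 30% H2O2, 0 °C; minor threo isomer removed on SiO2
Reagents that add atoms: hydrogen peroxide, OO
Why: This is a Brown hydroboration–oxidation of the 1,1-disubstituted enol ether in which sterics and enol-ether polarisation both send boron to C9, and acyclic 1,2-induction of the Still–Barrish/Houk type (C7–H inside, aryl anti to the bulky borane, C7–O outside) delivers hydrogen to the face of C8 that gives the anti (erythro) 7R,8S isomer.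

**Step 5**
Reactants: 11 O-benzyl erythro triol
Product: 12 target, (1R,2S)-1-(4-hydroxy-3,5-dimethoxyphenyl)-2-[4-(3-hydroxypropyl)-2,6-dimethoxyphenoxy]propane-1,3-diol
Conditions: H2 (1 atm), 10% Pd/C, EtOAc/EtOH, rt
Reagents that add atoms: none
Why: Neutral catalytic hydrogenolysis cleaves only the phenolic O–CH2Ph bond, whereas the secondary C7–OH and the C8 alkyl aryl ether are inert at 1 atm without acid, so both stereocentres stay untouched.

**Compound list**
1 | 4-allyl-2,6-dimethoxyphenol | C=CCc1cc(OC)c(O)c(OC)c1 | starting material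
2 | bis(9-BBN) adduct: aryl O–B(9-BBN) borinate carrying a 3-(9-BBN-9-yl)propyl chain | COc1cc(CCCB2C3CCCC2CCC3)cc(OC)c1OB1C2CCCC1CCC2 | intermediate
3 | 4-(3-hydroxypropyl)-2,6-dimethoxyphenol (dihydrosinapyl alcohol) | COc1cc(CCCO)cc(OC)c1O | intermediate
4 | 3-[4-(ethenyloxy)-3,5-dimethoxyphenyl]propan-1-ol | C=COc1c(OC)cc(CCCO)cc1OC | intermediate
5 | 4-(benzyloxy)-3,5-dimethoxybenzaldehyde | COc1cc(C=O)cc(OC)c1OCc1ccccc1 | starting material
6 | lithium 3-{3,5-dimethoxy-4-[(1-lithioethenyl)oxy]phenyl}propan-1-olate | [Li]OCCCc1cc(OC)c(OC([Li])=C)c(OC)c1 | intermediate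
7 | ethylzinc alkoxide of 4 carrying an ethylzinc group on the α-vinyl carbon | CC[Zn]OCCCc1cc(OC)c(OC(=C)[Zn]CC)c(OC)c1 | intermediate
8 | bis(ethylzinc) alkoxide of 9 (C7 R) | COc1cc(cc(OC)c1OCc1ccccc1)[C@@H](O[Zn]CC)C(=C)Oc1c(OC)cc(CCCO[Zn]CC)cc1OC | intermediate
9 | (1R)-1-[4-(benzyloxy)-3,5-dimethoxyphenyl]-2-[4-(3-hydroxypropyl)-2,6-dimethoxyphenoxy]prop-2-en-1-ol | COc1cc(cc(OC)c1OCc1ccccc1)[C@@H](O)C(=C)Oc1c(OC)cc(CCCO)cc1OC | intermediate
10 | tris(9-BBN) adduct (7R,8S): C9–B(9-BBN), with the C7–O and side-chain O as 9-BBN borinates | COc1cc(cc(OC)c1OCc1ccccc1)[C@@H](OB1C2CCCC1CCC2)[C@H](CB1C2CCCC1CCC2)Oc1c(OC)cc(CCCOB2C3CCCC2CCC3)cc1OC | intermediate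
11 | (1R,2S)-1-[4-(benzyloxy)-3,5-dimethoxyphenyl]-2-[4-(3-hydroxypropyl)-2,6-dimethoxyphenoxy]propane-1,3-diol | COc1cc(cc(OC)c1OCc1ccccc1)[C@@H](O)[C@H](CO)Oc1c(OC)cc(CCCO)cc1OC | intermediate
12 | (1R,2S)-1-(4-hydroxy-3,5-dimethoxyphenyl)-2-[4-(3-hydroxypropyl)-2,6-dimethoxyphenoxy]propane-1,3-diol | COc1cc([C@@H](O)[C@H](CO)Oc2c(OC)cc(CCCO)cc2OC)cc(OC)c1O | target

**Totals**
Total step count: 5. Longest linear sequence: 5 (1 → 3 → 4 → 9 → 11 → 12). Compound 5 enters as bought.

**Steps most likely to fail**

**Step 3.**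
- *Risks:* The α-lithiated aryl vinyl ether may lose aryloxide. Ethyl transfer may compete with vinyl transfer. The α-oxygenated vinylzinc may give only moderate ee.
- *Fallback:* This separates bond formation from stereoinduction. It sets out from 4 and 5 and comes back at 9.
  - The dilithio species 6 is added directly to 5 (THF, −78 °C, no zinc, no ligand) to give the racemic allylic alcohol F1.
  - MnO2 (CH2Cl2, rt) oxidises only the benzylic and allylic carbinol to the 2-aryloxy enone F2.
  - Me-CBS oxazaborolidine (20 mol %, its enantiomer selected for the R alcohol) with catecholborane (toluene, −78 °C) then gives 9. The electron-rich aryl group stays coplanar with the carbonyl and acts as the small group, while the twisted α-aryloxyvinyl group acts as the large one.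
- If the lithiation itself fails, the fallback under step 4 avoids it altogether.

**Step 4.**
- *Risks:* The β-aryloxyalkylborane may eliminate aryloxide. The hindered enol ether may react slowly. The gauche arrangement of the C7–O and C8–O bonds in the favoured transition state may erode the anti selectivity.
- *Fallback:* This sets C8 together with C7 in a closed transition state. It sets out from 3 (with 5) and comes back at 11, by-passing 4 to 10.
  - Phenol 3 is O-propargylated (propargyl bromide, K2CO3, acetone, reflux) to the aryl propargyl ether F3.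
  - CuCl/Xantphos/NaOt-Bu-catalysed protoboration with B2pin2 and MeOH gives the (E)-3-aryloxyprop-1-enyl pinacol boronate F4.
  - [Ir(cod)(PPh2Me)2]PF6 (3 mol %, activated with H2) moves the double bond to give the (E)-γ-aryloxyallyl pinacol boronate F5, an α-aryloxy carbanion equivalent.
  - In the same flask F5 adds to 5 under catalysis by (S)-TRIP [(S)-3,3'-bis(2,4,6-triisopropylphenyl)-BINOL hydrogen phosphate] through a chair transition state to give the anti homoallylic alcohol F6. The E geometry gives the anti relationship, and the acid enantiomer is chosen by analogy for Si-face attack.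
  - Lemieux–Johnson cleavage (K2OsO4·2H2O, NaIO4, 2,6-lutidine, dioxane–H2O) gives the α-aryloxy aldehyde F7, which is reduced at once with NaBH4 (MeOH, 0 °C) to 11.

**Step 2.**
- *Risks:* The 4-alkyl-2,6-dimethoxyphenol is hindered, and divalent copper oxidises it easily.
- *Fallback:* This builds the vinyl group by alkylation and elimination, with no oxidant. It sets out from 3 and comes back at 4.
  - 1,2-Dibromoethane (5 equiv, K2CO3, acetone, reflux) gives the 2-bromoethyl aryl ether F8.
  - KOt-Bu (2.2 equiv, THF, 0 °C) effects E2 elimination to 4.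

**Further compounds**
F1 | step 3 | racemic 1-[4-(benzyloxy)-3,5-dimethoxyphenyl]-2-[4-(3-hydroxypropyl)-2,6-dimethoxyphenoxy]prop-2-en-1-ol | COc1cc(cc(OC)c1OCc1ccccc1)C(O)C(=C)Oc1c(OC)cc(CCCO)cc1OC
F2 | step 3 | 1-[4-(benzyloxy)-3,5-dimethoxyphenyl]-2-[4-(3-hydroxypropyl)-2,6-dimethoxyphenoxy]prop-2-en-1-one | COc1cc(cc(OC)c1OCc1ccccc1)C(=O)C(=C)Oc1c(OC)cc(CCCO)cc1OC
F3 | step 4 | 3-[3,5-dimethoxy-4-(prop-2-yn-1-yloxy)phenyl]propan-1-ol | C#CCOc1c(OC)cc(CCCO)cc1OC
F4 | step 4 | (E)-3-[4-(3-hydroxypropyl)-2,6-dimethoxyphenoxy]prop-1-enylboronic acid pinacol ester | CC1(C)OB(/C=C/COc2c(OC)cc(CCCO)cc2OC)OC1(C)C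
F5 | step 4 | (E)-3-[4-(3-hydroxypropyl)-2,6-dimethoxyphenoxy]prop-2-enylboronic acid pinacol ester | CC1(C)OB(C/C=C/Oc2c(OC)cc(CCCO)cc2OC)OC1(C)C
F6 | step 4 | (1R,2S)-1-[4-(benzyloxy)-3,5-dimethoxyphenyl]-2-[4-(3-hydroxypropyl)-2,6-dimethoxyphenoxy]but-3-en-1-ol | COc1cc(cc(OC)c1OCc1ccccc1)[C@@H](O)[C@H](C=C)Oc1c(OC)cc(CCCO)cc1OC
F7 | step 4 | (2R,3R)-3-[4-(benzyloxy)-3,5-dimethoxyphenyl]-3-hydroxy-2-[4-(3-hydroxypropyl)-2,6-dimethoxyphenoxy]propanal | COc1cc(cc(OC)c1OCc1ccccc1)[C@@H](O)[C@H](C=O)Oc1c(OC)cc(CCCO)cc1OC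
F8 | step 2 | 3-[4-(2-bromoethoxy)-3,5-dimethoxyphenyl]propan-1-ol | BrCCOc1c(OC)cc(CCCO)cc1OC
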